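## Structural features

The target is a 2,2-disubstituted chroman in which benzene ring A (C4a, C5, C6, C7, C8, C8a) is fused along C4a–C8a to dihydropyran ring B (O1, C2, C3, C4). Ring A is pentasubstituted: methoxy at C5, the only ring hydrogen at C6, the palmitoyloxymethyl group at C7, a formyl group at C8, and O1 and C4 on the fusion carbons. C2 is the sole stereocentre, an (S)-configured, fully substituted ether carbon carrying O1, C3, a methyl group and the side chain C1'H2–C2'(=O)–C3'H=C4'(CH3)2; it has no stereogenic neighbour that could relay or correct its configuration. The C2' ketone is β to O1, so base can expel the phenoxide (E1cB), open ring B and lose the configuration on reclosure; the enone, the benzylic ester and the formyl/oxymethyl pair on C8/C7 (lactol formation once the C7 oxygen is free) are further weak points. The real difficulty is twofold: a tertiary ether stereocentre that cannot be made by substitution at carbon, and a benzene ring whose five substituents must be placed without regiochemical doubt. The key step uses the fact that C2 is bonded to O1 and that C3 lies between C2 and the benzylic carbon C4: with C4 as a ketone on C4a, a carbene at C3 finds the O1-activated C2–H bond of a secondary aryl ether at the 1,6 position, closes ring B at C2–C3 and turns the secondary ether into the tertiary one.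

## Logic of the disconnections

**28 to 25 and 26.** The ester C–O bond at the C7 oxymethyl group is cut and the C8 formyl group is traced back to its dioxolane. The sixteen-carbon chain is best attached last, and the acetal keeps the C7 hydroxymethyl group and the C8 aldehyde from meeting as a lactol. The gain is 25, which has neither the lipophilic chain nor a free aldehyde. The forward step must be mild (weak amine base, then dilute acid), because from 24 onward O1 is β to a ketone.

**25 to 21 and 22 (through 24 and 23).** The C2'–C3' bond is cut. This removes the enone as a commercial four-carbon alkenyl nucleophile, 22, and leaves an aldehyde at C2'; the enone level returns by allylic oxidation of 23. Addition to 21 must outrun its enolisation, since 21 is a β-aryloxy aldehyde, and the oxidation and the C7 desilylation must avoid strong base.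

**21 to 15 (through 20, 19, 18 and 16).** Only functional groups change: the C2' aldehyde goes back to a protected primary alcohol, and the C4 methylene back to the C4 ketone that the key step needs. The C4 oxygen has to leave in the presence of two other benzylic C–O functions (C7 silyloxymethyl, C8 acetal). It is therefore removed by reduction, elimination to 18 and hydrogenation of C3=C4, not by hydrogenolysis or ionic reduction. For the same reason the side-chain oxygen is not carried as a benzyl ether; it is a silyl ether more labile than the one at C7, so that each can be removed in its turn.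

**15 to 14.** The C2–C3 bond is cut. This is the strategic simplification: ring B and the quaternary centre disappear together, and what remains is an acyclic secondary aryl ether whose configuration comes from a cheap chiral alcohol. The forward step must insert a carbene into the C2–H bond with retention and in preference to the methoxy C–H bonds and the two ether oxygens.

**14 to 10 (through 12 and 11).** The diazo carbon is traced to the methyl group of 12 (diazo transfer), and the C4–C4a bond to 11 and an acetyl donor. A methyl ketone is preferred to a carboxylic acid at C4. An acid would compete with the phenol in the etherification, would need hydrolysis of a doubly flanked ester, and would have to pass through an acid chloride (HCl next to an acetal and two silyl ethers) and diazomethane. Lithiation of 10 must occur only between the two ether oxygens; this is the only ring C–H with two ortho oxygens.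

**10 to 6 and 8 (through 9); 8 to 7.** O1–C2 is cut as a Mitsunobu etherification with inversion. The ether is made before the acyl group is in place, so the phenol of 6 has one ortho substituent instead of two and is acidified by its ortho formyl group. The step must give clean SN2 inversion; the (S) centre of 7 is carried into 8 untouched.

**6 to 1 (through 5, 3 and 2).** The C8 formyl carbon is cut back to a bromine and the phenol to a methyl ether. Bromination of 1 fixes the C8 position by ordinary electrophilic regiochemistry, and the aldehyde then directs cleavage of the one methoxy group that must become O1. The C7 silyl ether has to survive an organolithium and a boron Lewis acid, which is why the more robust diphenyl silyl group is used there.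

## Other disconnections considered

**Alternative 1:** The cut runs through ring A at C4a–C5 and C6–C7, so the benzene ring is built last from the chiral bicyclic pyranopyranone A1 and the ketene acetal A2.
- Forward key step: the 2-pyrone of A1 would serve as the diene; decarboxylative cycloreversion of the adduct and loss of one methoxy group as the alcohol would give the chroman ester A3.
- In its favour: the polarity of the cycloaddition places all five ring A substituents, with no directed metalation and no selective demethylation. On arene regiocontrol this is the better plan.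
- Against it here: C2 must already be present in A1, so the tertiary-ether problem is only moved into the synthesis of A1. A3 carries a 4-methylpent-3-enyl chain, one oxidation short at C2'; a late oxidation of that allylic methylene would compete with two allylic methyl groups and the benzylic C4 methylene. The C8 ester must still be brought to the aldehyde beside the C7 oxymethyl group.
- Comparison: structurally it solves ring A and leaves C2 and C2' open, whereas the chosen plan does the reverse. Mechanistically a pericyclic cascade is as predictable as the insertion, so the two are equal there. In step count it should be shorter to the aromatic core but longer and less certain at the end.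

**Alternative 2:** The cut is at C4–C4a and C8a–O1, giving the iodophthalide A4 and the chiral-pool iodo alcohol A5.
- Forward key step: under palladium catalysis with a phosphine, a strained bicyclic alkene as transient mediator and a carbonate base, the primary iodide of A5 would alkylate the free ortho C–H of A4, and the aryl–palladium bond left at the ipso carbon would be closed by the tertiary alkoxide to give the lactone-fused chroman A6.
- In its favour: it is the most convergent of the four plans. The stereocentre is bought and no bond to it is ever formed or broken, so on stereochemical fidelity it is at least the equal of the chosen plan.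
- Against it here: C–O bond formation from a hindered tertiary alkoxide at palladium is the slowest kind of termination. A5 can cyclise on itself under base. A6 again lacks the C2' oxygen, and its lactone must be opened into a differentiated aldehyde and acyloxymethyl pair, which passes through the lactol that the chosen plan avoids.
- Comparison: structurally it uses the aryl iodide and the ortho C–H, where the chosen plan uses the O1-activated C2–H. Mechanistically it relies on a multi-step organometallic relay with several branch points, against one concerted insertion. It is better in step count to the ring system and worse in the oxidation-state corrections afterwards.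

**Alternative 3:** The cut is at C3–C4 and O1–C2, giving the ortho-hydroxybenzyl alcohol A7 and the cross-conjugated silyl trienol ether A8.
- Forward key step: a chiral BINOL-derived phosphoric acid would dehydrate A7 to the ortho-quinone methide A9; the terminal CH2 of A8 would add to the exocyclic carbon and the ring oxygen would close onto the resulting allylic cation, giving the silyl dienol ether A10, which is one hydrolysis from the target.
- In its favour: the whole side chain arrives at the right oxidation level and the palmitate and aldehyde are already in place. In step economy it is clearly the better plan.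
- Against it here: the phenol of A7 is hydrogen-bonded to its ortho formyl group, and A9 carries an acceptor that should make it short-lived. A8 has several nucleophilic carbons. The quaternary centre would be fixed in the C–O ring closure, where the catalyst must tell a methyl from an alkenyl group, and the acid catalyst can also protodesilylate A8.
- Comparison: structurally it uses the phenol/benzylic pair of ring A, which is equally sound. Mechanistically its stereocontrol is catalyst-based and open, against substrate-encoded and stereospecific in the chosen plan. It is shortest by far if the selectivity holds.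

Key step: step 10

Abbreviations: TBS = tert-butyldimethylsilyl; TBDPS = tert-butyldiphenylsilyl; DMP = Dess–Martin periodinane; chroman numbering and C1'–C4' for the side chain are used throughout.

Remark on the chemistry: 16, 17 and 23 are expected as mixtures of epimers at their carbinol carbon, which is of no consequence because that centre is later removed or oxidised; the change of the C2 descriptor from R (15 to 18) to S (19 onward) reflects only the CIP ranking of C3 against C1', not a change in spatial arrangement.

## Route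

Step 1
Reactants: 1 3,5-dimethoxybenzyl alcohol
Product: 2 (2-bromo-3,5-dimethoxyphenyl)methanol
Conditions: NBS (1.0 equiv), CH2Cl2, 0 °C to rt
Reagents that add atoms: N-bromosuccinimide, O=C1CCC(=O)N1Br
Why: Electrophilic aromatic bromination; the position next to the hydroxymethyl group is ortho to one methoxy group, para to the other and less shielded than the position between the two methoxy groups, so bromine should enter there and mark the carbon that becomes C8.

Step 2
Reactants: 2 (2-bromo-3,5-dimethoxyphenyl)methanol
Product: 3 [(2-bromo-3,5-dimethoxybenzyl)oxy](tert-butyl)diphenylsilane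
Conditions: TBDPSCl, imidazole, DMF, rt
Reagents that add atoms: tert-butyl(chloro)diphenylsilane, CC(C)(C)[Si](Cl)(c1ccccc1)c1ccccc1
Why: Standard silylation of a primary alcohol; the TBDPS ether is chosen because it has to outlast BCl3 in step 4 and has to remain when the side-chain TBS ether is removed in step 14.

Step 3
Reactants: 3 [(2-bromo-3,5-dimethoxybenzyl)oxy](tert-butyl)diphenylsilane
Product: 5 2-({[tert-butyl(diphenyl)silyl]oxy}methyl)-4,6-dimethoxybenzaldehyde, via aryllithium 4 (not isolated)
Conditions: n-BuLi (1.05 equiv), Et2O, −78 °C, 15 min; DMF, −78 to 0 °C; aq NH4Cl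
Reagents that add atoms: N,N-dimethylformamide, CN(C)C=O; n-butyllithium, [Li]CCCC (its lithium is held only in 4)
Why: Bromine–lithium exchange followed by formylation with DMF; the bromine fixes the site, and at −78 °C the aryllithium should be trapped before silyl migration from oxygen to carbon can set in.

Step 4
Reactants: 5 2-({[tert-butyl(diphenyl)silyl]oxy}methyl)-4,6-dimethoxybenzaldehyde
Product: 6 2-({[tert-butyl(diphenyl)silyl]oxy}methyl)-6-hydroxy-4-methoxybenzaldehyde
Conditions: BCl3 (1.2 equiv), CH2Cl2, −78 to −20 °C; aq NaHCO3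
Reagents that add atoms: none
Why: Chelation-controlled ether cleavage: BCl3 bound to the aldehyde oxygen delivers chloride only to the methyl group of the ortho methoxy, so the para methoxy (future C5–OMe) stays; the bulky silyl ether on a ring deactivated by the complexed aldehyde should survive the short cold exposure.

Step 5
Reactants: 7 (S)-butane-1,3-diol
Product: 8 (2S)-4-{[tert-butyl(dimethyl)silyl]oxy}butan-2-ol
Conditions: TBSCl (1.0 equiv), imidazole, CH2Cl2, −10 °C
Reagents that add atoms: tert-butyl(chloro)dimethylsilane, CC(C)(C)[Si](C)(C)Cl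
Why: Selective silylation of the primary hydroxyl of a 1,3-diol with one equivalent of silyl chloride at low temperature; the stereocentre is not touched and stays (S).

Step 6
Reactants: 6 2-({[tert-butyl(diphenyl)silyl]oxy}methyl)-6-hydroxy-4-methoxybenzaldehyde; 8 (2S)-4-{[tert-butyl(dimethyl)silyl]oxy}butan-2-ol
Product: 9 2-{[(2R)-4-{[tert-butyl(dimethyl)silyl]oxy}butan-2-yl]oxy}-6-({[tert-butyl(diphenyl)silyl]oxy}methyl)-4-methoxybenzaldehyde
Conditions: PPh3, DIAD, toluene, 0 °C to rt
Reagents that add atoms: none
Why: Mitsunobu etherification: the acidic salicylaldehyde-type phenol, which has only one ortho substituent at this stage, displaces the activated secondary alcohol by SN2, so the (S) carbinol becomes the (R) aryl ether; this step encodes the configuration of C2.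

Step 7
Reactants: 9 2-{[(2R)-4-{[tert-butyl(dimethyl)silyl]oxy}butan-2-yl]oxy}-6-({[tert-butyl(diphenyl)silyl]oxy}methyl)-4-methoxybenzaldehyde
Product: 10 2-[2-{[(2R)-4-{[tert-butyl(dimethyl)silyl]oxy}butan-2-yl]oxy}-6-({[tert-butyl(diphenyl)silyl]oxy}methyl)-4-methoxyphenyl]-1,3-dioxolane
Conditions: (TMSOCH2)2, TMSOTf (5 mol %), CH2Cl2, −78 to −20 °C; pyridine
Reagents that add atoms: 1,2-bis(trimethylsilyloxy)ethane, C[Si](C)(C)OCCO[Si](C)(C)C
Why: Noyori acetalisation converts even electron-rich, flanked aldehydes at low temperature and leaves both silyl ethers untouched; the dioxolane masks the aldehyde for the organolithium, hydride and Grignard steps.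

Step 8
Reactants: 10 2-[2-{[(2R)-4-{[tert-butyl(dimethyl)silyl]oxy}butan-2-yl]oxy}-6-({[tert-butyl(diphenyl)silyl]oxy}methyl)-4-methoxyphenyl]-1,3-dioxolane
Product: 12 1-[2-{[(2R)-4-{[tert-butyl(dimethyl)silyl]oxy}butan-2-yl]oxy}-4-({[tert-butyl(diphenyl)silyl]oxy}methyl)-3-(1,3-dioxolan-2-yl)-6-methoxyphenyl]ethan-1-one, via aryllithium 11 (not isolated)
Conditions: n-BuLi, TMEDA, THF, 0 °C, 1 h; MeCON(OMe)Me, −78 to 0 °C; aq NH4Cl
Reagents that add atoms: N-methoxy-N-methylacetamide, CC(=O)N(C)OC; n-butyllithium, [Li]CCCC (its lithium is held only in 11)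
Why: Directed ortho-metalation: the only ring C–H flanked by two ether oxygens is the most acidic and should be lithiated; the aryllithium adds to the N-methoxy-N-methylamide to give a chelated adduct that collapses to the methyl ketone only on work-up, so no over-addition occurs.

Step 9
Reactants: 12 1-[2-{[(2R)-4-{[tert-butyl(dimethyl)silyl]oxy}butan-2-yl]oxy}-4-({[tert-butyl(diphenyl)silyl]oxy}methyl)-3-(1,3-dioxolan-2-yl)-6-methoxyphenyl]ethan-1-one
Product: 14 2-diazo-1-[2-{[(2R)-4-{[tert-butyl(dimethyl)silyl]oxy}butan-2-yl]oxy}-4-({[tert-butyl(diphenyl)silyl]oxy}methyl)-3-(1,3-dioxolan-2-yl)-6-methoxyphenyl]ethan-1-one, via trifluoroacetyl diketone 13 (not isolated)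
Conditions: LiN(SiMe3)2, THF, −78 °C; CF3CO2CH2CF3, −78 °C; aq NH4Cl; then 4-acetamidobenzenesulfonyl azide, Et3N, H2O (1 equiv), MeCN, rt
Reagents that add atoms: 4-acetamidobenzenesulfonyl azide, CC(=O)Nc1ccc(cc1)S(=O)(=O)N=[N+]=[N-]; 2,2,2-trifluoroethyl trifluoroacetate, FC(F)(F)COC(=O)C(F)(F)F (its acyl group is held only in 13)
Why: Detrifluoroacetylative diazo transfer (Danheiser type): the kinetic lithium enolate is trifluoroacetylated, and the activated 1,3-diketone takes the diazo group from the sulfonyl azide and passes its trifluoroacetyl group to the sulfonamide; the diazomethyl ketone is reached without acid chloride, acid or diazomethane.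

Step 10
Reactants: 14 2-diazo-1-[2-{[(2R)-4-{[tert-butyl(dimethyl)silyl]oxy}butan-2-yl]oxy}-4-({[tert-butyl(diphenyl)silyl]oxy}methyl)-3-(1,3-dioxolan-2-yl)-6-methoxyphenyl]ethan-1-one
Product: 15 (2R)-2-(2-{[tert-butyl(dimethyl)silyl]oxy}ethyl)-7-({[tert-butyl(diphenyl)silyl]oxy}methyl)-8-(1,3-dioxolan-2-yl)-5-methoxy-2-methylchroman-4-one
Conditions: Rh2(OAc)4 (1 mol %), CH2Cl2 (0.01 M), reflux, slow addition of 14
Reagents that add atoms: none
Why: Rh2(OAc)4 releases N2 from 14 and forms an electrophilic rhodium carbene at C3; the C2–H bond, made hydridic by the O1 lone pair, interacts with the empty carbene orbital, and C–H cleavage and C2–C3 bond formation occur in one three-centre event that frees the catalyst. The closest known reaction type is the dirhodium-catalysed C–H insertion of ortho-alkoxyaryl diazoketones to chroman-4-ones, together with the established retention of configuration in carbene insertion into stereogenic tertiary C–H bonds. Ring B is closed by a 1,6 insertion (C3, C4, C4a, C8a, O1, C2) through a six-membered transition state; no five-membered C–H alternative exists because the 1,5 atom is O1 itself. The configuration of the new quaternary C2 is controlled by the substrate alone: the C–C bond forms on the face from which hydrogen departs, so the (R) ether of 14 should give (R)-15 with the same spatial arrangement, and an achiral catalyst suffices. The step needs C2–H insertion to win over insertion into the C5 methoxy C–H bonds (also 1,6, but primary and less hydridic), over oxonium ylide formation at O1 or the methoxy oxygen (the follow-up 1,2-shift of a secondary alkyl group is slow) and over carbene dimerisation (slow addition, high dilution). The substrate helps: the silyl-protected side chain offers no activated C–H bond or π system within reach, the acetal C–H is meta to the acyl carbon and cannot be reached, and the two ortho substituents hold the carbene next to the ether groups. If the acetate catalyst is not selective enough, Rh2(NHCOCH3)4 or Rh2(O2CCPh3)4 can be used to tune the carbene.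

Step 11
Reactants: 15 (2R)-2-(2-{[tert-butyl(dimethyl)silyl]oxy}ethyl)-7-({[tert-butyl(diphenyl)silyl]oxy}methyl)-8-(1,3-dioxolan-2-yl)-5-methoxy-2-methylchroman-4-one
Product: 16 (2R,4RS)-2-(2-{[tert-butyl(dimethyl)silyl]oxy}ethyl)-7-({[tert-butyl(diphenyl)silyl]oxy}methyl)-8-(1,3-dioxolan-2-yl)-5-methoxy-2-methylchroman-4-ol
Conditions: NaBH4, MeOH/THF, 0 °C
Reagents that add atoms: none
Why: Hydride reduction of the aryl ketone; both C4 epimers are acceptable because C4 becomes sp2 in the next step, and the short cold reaction keeps the β-aryloxy ketone from ring opening.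

Step 12
Reactants: 16 (2R,4RS)-2-(2-{[tert-butyl(dimethyl)silyl]oxy}ethyl)-7-({[tert-butyl(diphenyl)silyl]oxy}methyl)-8-(1,3-dioxolan-2-yl)-5-methoxy-2-methylchroman-4-ol
Product: 18 (2R)-2-(2-{[tert-butyl(dimethyl)silyl]oxy}ethyl)-7-({[tert-butyl(diphenyl)silyl]oxy}methyl)-8-(1,3-dioxolan-2-yl)-5-methoxy-2-methyl-2H-chromene, via C4 mesylate 17 (not isolated)
Conditions: MsCl, Et3N (4 equiv), CH2Cl2, 0 to 40 °C
Reagents that add atoms: methanesulfonyl chloride, CS(=O)(=O)Cl (its atoms are held only in 17)
Why: Sulfonylation of a benzylic alcohol whose cation is stabilised by two ortho oxygen substituents (O1 and C5–OMe) should lead to E1-type elimination in the presence of Et3N and give the conjugated 2H-chromene; the medium stays basic, so the acetal and both silyl ethers are safe.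

Step 13
Reactants: 18 (2R)-2-(2-{[tert-butyl(dimethyl)silyl]oxy}ethyl)-7-({[tert-butyl(diphenyl)silyl]oxy}methyl)-8-(1,3-dioxolan-2-yl)-5-methoxy-2-methyl-2H-chromene
Product: 19 (2S)-2-(2-{[tert-butyl(dimethyl)silyl]oxy}ethyl)-7-({[tert-butyl(diphenyl)silyl]oxy}methyl)-8-(1,3-dioxolan-2-yl)-5-methoxy-2-methylchroman
Conditions: H2 (1 atm), 5% Pd/C, EtOAc, pyridine (0.5 equiv), rt
Reagents that add atoms: none
Why: Catalytic hydrogenation of a cis-disubstituted styrene-type alkene is far faster than hydrogenolysis of the benzylic silyl ether or the aryl acetal, and pyridine suppresses benzylic C–O cleavage further; C2 is not affected.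

Step 14
Reactants: 19 (2S)-2-(2-{[tert-butyl(dimethyl)silyl]oxy}ethyl)-7-({[tert-butyl(diphenyl)silyl]oxy}methyl)-8-(1,3-dioxolan-2-yl)-5-methoxy-2-methylchroman
Product: 20 2-[(2S)-7-({[tert-butyl(diphenyl)silyl]oxy}methyl)-8-(1,3-dioxolan-2-yl)-5-methoxy-2-methylchroman-2-yl]ethan-1-ol
Conditions: HF·pyridine, pyridine, THF, 0 °C to rt
Reagents that add atoms: none
Why: Buffered HF·pyridine cleaves a primary TBS ether much faster than a TBDPS ether, and the excess pyridine keeps the medium from hydrolysing the dioxolane.

Step 15
Reactants: 20 2-[(2S)-7-({[tert-butyl(diphenyl)silyl]oxy}methyl)-8-(1,3-dioxolan-2-yl)-5-methoxy-2-methylchroman-2-yl]ethan-1-ol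
Product: 21 2-[(2S)-7-({[tert-butyl(diphenyl)silyl]oxy}methyl)-8-(1,3-dioxolan-2-yl)-5-methoxy-2-methylchroman-2-yl]acetaldehyde
Conditions: DMP, NaHCO3, CH2Cl2, 0 °C to rt
Reagents that add atoms: none
Why: Dess–Martin oxidation under bicarbonate buffer gives the aldehyde without acid or strong base, which matters because 21 is a β-aryloxy aldehyde; it is used directly.

Step 16
Reactants: 21 2-[(2S)-7-({[tert-butyl(diphenyl)silyl]oxy}methyl)-8-(1,3-dioxolan-2-yl)-5-methoxy-2-methylchroman-2-yl]acetaldehyde; 22 2-methylprop-1-enylmagnesium bromide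
Product: 23 1-[(2S)-7-({[tert-butyl(diphenyl)silyl]oxy}methyl)-8-(1,3-dioxolan-2-yl)-5-methoxy-2-methylchroman-2-yl]-4-methylpent-3-en-2-ol
Conditions: THF, −78 °C; aq NH4Cl at −78 °C
Reagents that add atoms: none
Why: 1,2-Addition of an alkenyl Grignard reagent to an aldehyde at −78 °C, where addition should outrun enolisation; the new carbinol centre is formed without control and is removed by the following oxidation.

Step 17
Reactants: 23 1-[(2S)-7-({[tert-butyl(diphenyl)silyl]oxy}methyl)-8-(1,3-dioxolan-2-yl)-5-methoxy-2-methylchroman-2-yl]-4-methylpent-3-en-2-ol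
Product: 24 1-[(2S)-7-({[tert-butyl(diphenyl)silyl]oxy}methyl)-8-(1,3-dioxolan-2-yl)-5-methoxy-2-methylchroman-2-yl]-4-methylpent-3-en-2-one
Conditions: MnO2 (activated, excess), CH2Cl2, rt
Reagents that add atoms: none
Why: MnO2 oxidises allylic alcohols selectively under neutral, heterogeneous conditions, so the β-aryloxy enone is formed without base that could open ring B.

Step 18
Reactants: 24 1-[(2S)-7-({[tert-butyl(diphenyl)silyl]oxy}methyl)-8-(1,3-dioxolan-2-yl)-5-methoxy-2-methylchroman-2-yl]-4-methylpent-3-en-2-one
Product: 25 1-[(2S)-8-(1,3-dioxolan-2-yl)-7-(hydroxymethyl)-5-methoxy-2-methylchroman-2-yl]-4-methylpent-3-en-2-one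
Conditions: TBAF, AcOH (1:1), THF, 0 °C to rt
Reagents that add atoms: none
Why: Fluoride-induced desilylation buffered with one equivalent of acetic acid keeps the medium close to neutral, which should avoid both E1cB opening of ring B and acid-promoted acetal exchange with the freed hydroxyl.

Step 19
Reactants: 25 1-[(2S)-8-(1,3-dioxolan-2-yl)-7-(hydroxymethyl)-5-methoxy-2-methylchroman-2-yl]-4-methylpent-3-en-2-one; 26 palmitoyl chloride
Product: 28 [(2S)-8-formyl-5-methoxy-2-methyl-2-(4-methyl-2-oxopent-3-en-1-yl)chroman-7-yl]methyl hexadecanoate, via palmitate acetal 27 (not isolated)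
Conditions: pyridine, DMAP (5 mol %), CH2Cl2, 0 °C; then THF, 1 M aq HCl, rt
Reagents that add atoms: water, O
Why: Acylation of the primary benzylic alcohol by the acid chloride under pyridine/DMAP catalysis, followed in the same flask by hydrolysis of the electron-rich aryl dioxolane with dilute acid; the formyl group appears only after the neighbouring oxygen is acylated, so no lactol can form.

## Compound list

1 | 3,5-dimethoxybenzyl alcohol | COc1cc(CO)cc(OC)c1 | starting material
2 | (2-bromo-3,5-dimethoxyphenyl)methanol | COc1cc(CO)c(Br)c(OC)c1 | intermediate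
3 | [(2-bromo-3,5-dimethoxybenzyl)oxy](tert-butyl)diphenylsilane | COc1cc(CO[Si](c2ccccc2)(c2ccccc2)C(C)(C)C)c(Br)c(OC)c1 | intermediate
4 | [2-({[tert-butyl(diphenyl)silyl]oxy}methyl)-4,6-dimethoxyphenyl]lithium | COc1cc(CO[Si](c2ccccc2)(c2ccccc2)C(C)(C)C)c([Li])c(OC)c1 | intermediate
5 | 2-({[tert-butyl(diphenyl)silyl]oxy}methyl)-4,6-dimethoxybenzaldehyde | COc1cc(CO[Si](c2ccccc2)(c2ccccc2)C(C)(C)C)c(C=O)c(OC)c1 | intermediate
6 | 2-({[tert-butyl(diphenyl)silyl]oxy}methyl)-6-hydroxy-4-methoxybenzaldehyde | COc1cc(O)c(C=O)c(CO[Si](c2ccccc2)(c2ccccc2)C(C)(C)C)c1 | intermediate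
7 | (S)-butane-1,3-diol | C[C@H](O)CCO | starting material
8 | (2S)-4-{[tert-butyl(dimethyl)silyl]oxy}butan-2-ol | C[C@H](O)CCO[Si](C)(C)C(C)(C)C | intermediate
9 | 2-{[(2R)-4-{[tert-butyl(dimethyl)silyl]oxy}butan-2-yl]oxy}-6-({[tert-butyl(diphenyl)silyl]oxy}methyl)-4-methoxybenzaldehyde | COc1cc(O[C@H](C)CCO[Si](C)(C)C(C)(C)C)c(C=O)c(CO[Si](c2ccccc2)(c2ccccc2)C(C)(C)C)c1 | intermediate
10 | 2-[2-{[(2R)-4-{[tert-butyl(dimethyl)silyl]oxy}butan-2-yl]oxy}-6-({[tert-butyl(diphenyl)silyl]oxy}methyl)-4-methoxyphenyl]-1,3-dioxolane | COc1cc(O[C@H](C)CCO[Si](C)(C)C(C)(C)C)c(C2OCCO2)c(CO[Si](c2ccccc2)(c2ccccc2)C(C)(C)C)c1 | intermediate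
11 | [2-{[(2R)-4-{[tert-butyl(dimethyl)silyl]oxy}butan-2-yl]oxy}-4-({[tert-butyl(diphenyl)silyl]oxy}methyl)-3-(1,3-dioxolan-2-yl)-6-methoxyphenyl]lithium | COc1c([Li])c(O[C@H](C)CCO[Si](C)(C)C(C)(C)C)c(C2OCCO2)c(CO[Si](c2ccccc2)(c2ccccc2)C(C)(C)C)c1 | intermediate
12 | 1-[2-{[(2R)-4-{[tert-butyl(dimethyl)silyl]oxy}butan-2-yl]oxy}-4-({[tert-butyl(diphenyl)silyl]oxy}methyl)-3-(1,3-dioxolan-2-yl)-6-methoxyphenyl]ethan-1-one | COc1c(C(C)=O)c(O[C@H](C)CCO[Si](C)(C)C(C)(C)C)c(C2OCCO2)c(CO[Si](c2ccccc2)(c2ccccc2)C(C)(C)C)c1 | intermediate
13 | 1-[2-{[(2R)-4-{[tert-butyl(dimethyl)silyl]oxy}butan-2-yl]oxy}-4-({[tert-butyl(diphenyl)silyl]oxy}methyl)-3-(1,3-dioxolan-2-yl)-6-methoxyphenyl]-4,4,4-trifluorobutane-1,3-dione | COc1c(C(=O)CC(=O)C(F)(F)F)c(O[C@H](C)CCO[Si](C)(C)C(C)(C)C)c(C2OCCO2)c(CO[Si](c2ccccc2)(c2ccccc2)C(C)(C)C)c1 | intermediate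
14 | 2-diazo-1-[2-{[(2R)-4-{[tert-butyl(dimethyl)silyl]oxy}butan-2-yl]oxy}-4-({[tert-butyl(diphenyl)silyl]oxy}methyl)-3-(1,3-dioxolan-2-yl)-6-methoxyphenyl]ethan-1-one | [N-]=[N+]=CC(=O)c1c(OC)cc(CO[Si](c2ccccc2)(c2ccccc2)C(C)(C)C)c(C2OCCO2)c1O[C@H](C)CCO[Si](C)(C)C(C)(C)C | intermediate
15 | (2R)-2-(2-{[tert-butyl(dimethyl)silyl]oxy}ethyl)-7-({[tert-butyl(diphenyl)silyl]oxy}methyl)-8-(1,3-dioxolan-2-yl)-5-methoxy-2-methylchroman-4-one | CC(C)(C)[Si](c1ccccc1)(c1ccccc1)OCc1cc(OC)c2c(c1C3OCCO3)O[C@](C)(CCO[Si](C)(C)C(C)(C)C)CC2=O | intermediate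
16 | (2R,4RS)-2-(2-{[tert-butyl(dimethyl)silyl]oxy}ethyl)-7-({[tert-butyl(diphenyl)silyl]oxy}methyl)-8-(1,3-dioxolan-2-yl)-5-methoxy-2-methylchroman-4-ol | CC(C)(C)[Si](c1ccccc1)(c1ccccc1)OCc1cc(OC)c2c(c1C3OCCO3)O[C@](C)(CCO[Si](C)(C)C(C)(C)C)CC2O | intermediate
17 | (2R,4RS)-2-(2-{[tert-butyl(dimethyl)silyl]oxy}ethyl)-7-({[tert-butyl(diphenyl)silyl]oxy}methyl)-8-(1,3-dioxolan-2-yl)-5-methoxy-2-methylchroman-4-yl methanesulfonate | CC(C)(C)[Si](c1ccccc1)(c1ccccc1)OCc1cc(OC)c2c(c1C3OCCO3)O[C@](C)(CCO[Si](C)(C)C(C)(C)C)CC2OS(C)(=O)=O | intermediate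
18 | (2R)-2-(2-{[tert-butyl(dimethyl)silyl]oxy}ethyl)-7-({[tert-butyl(diphenyl)silyl]oxy}methyl)-8-(1,3-dioxolan-2-yl)-5-methoxy-2-methyl-2H-chromene | CC(C)(C)[Si](c1ccccc1)(c1ccccc1)OCc1cc(OC)c2c(c1C3OCCO3)O[C@](C)(CCO[Si](C)(C)C(C)(C)C)C=C2 | intermediate
19 | (2S)-2-(2-{[tert-butyl(dimethyl)silyl]oxy}ethyl)-7-({[tert-butyl(diphenyl)silyl]oxy}methyl)-8-(1,3-dioxolan-2-yl)-5-methoxy-2-methylchroman | CC(C)(C)[Si](c1ccccc1)(c1ccccc1)OCc1cc(OC)c2c(c1C3OCCO3)O[C@](C)(CCO[Si](C)(C)C(C)(C)C)CC2 | intermediate
20 | 2-[(2S)-7-({[tert-butyl(diphenyl)silyl]oxy}methyl)-8-(1,3-dioxolan-2-yl)-5-methoxy-2-methylchroman-2-yl]ethan-1-ol | CC(C)(C)[Si](c1ccccc1)(c1ccccc1)OCc1cc(OC)c2c(c1C3OCCO3)O[C@](C)(CCO)CC2 | intermediate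
21 | 2-[(2S)-7-({[tert-butyl(diphenyl)silyl]oxy}methyl)-8-(1,3-dioxolan-2-yl)-5-methoxy-2-methylchroman-2-yl]acetaldehyde | CC(C)(C)[Si](c1ccccc1)(c1ccccc1)OCc1cc(OC)c2c(c1C3OCCO3)O[C@](C)(CC=O)CC2 | intermediate
22 | 2-methylprop-1-enylmagnesium bromide | CC(C)=C[Mg]Br | starting material
23 | 1-[(2S)-7-({[tert-butyl(diphenyl)silyl]oxy}methyl)-8-(1,3-dioxolan-2-yl)-5-methoxy-2-methylchroman-2-yl]-4-methylpent-3-en-2-ol (both carbinol epimers) | CC(C)(C)[Si](c1ccccc1)(c1ccccc1)OCc1cc(OC)c2c(c1C3OCCO3)O[C@](C)(CC(O)C=C(C)C)CC2 | intermediate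
24 | 1-[(2S)-7-({[tert-butyl(diphenyl)silyl]oxy}methyl)-8-(1,3-dioxolan-2-yl)-5-methoxy-2-methylchroman-2-yl]-4-methylpent-3-en-2-one | CC(C)(C)[Si](c1ccccc1)(c1ccccc1)OCc1cc(OC)c2c(c1C3OCCO3)O[C@](C)(CC(=O)C=C(C)C)CC2 | intermediate
25 | 1-[(2S)-8-(1,3-dioxolan-2-yl)-7-(hydroxymethyl)-5-methoxy-2-methylchroman-2-yl]-4-methylpent-3-en-2-one | OCc1cc(OC)c2c(c1C3OCCO3)O[C@](C)(CC(=O)C=C(C)C)CC2 | intermediate
26 | palmitoyl chloride (hexadecanoyl chloride) | CCCCCCCCCCCCCCCC(=O)Cl | starting material
27 | [(2S)-8-(1,3-dioxolan-2-yl)-5-methoxy-2-methyl-2-(4-methyl-2-oxopent-3-en-1-yl)chroman-7-yl]methyl hexadecanoate | CCCCCCCCCCCCCCCC(=O)OCc1cc(OC)c2c(c1C3OCCO3)O[C@](C)(CC(=O)C=C(C)C)CC2 | intermediate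
28 | [(2S)-8-formyl-5-methoxy-2-methyl-2-(4-methyl-2-oxopent-3-en-1-yl)chroman-7-yl]methyl hexadecanoate (CNP0228756.1) | CCCCCCCCCCCCCCCC(=O)OCc1cc(OC)c2c(c1C=O)O[C@](C)(CC(=O)C=C(C)C)CC2 | target

## Step count and least certain steps

Total step count: 19 (18 on the main line plus the one-step preparation of 8). Longest linear sequence: 18 steps, from 1 to 28 (steps 1 to 4 and 6 to 19).

**Step 10 (key step).**
- Risk: diversion of the carbene into oxonium ylide formation at O1 or at the methoxy oxygen followed by alkyl migration, insertion into a methoxy C–H bond, or carbene dimerisation. The acceptor-only carbene is very electrophilic and has two ether oxygens at its 1,5 positions.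
- Fallback: it sets out from 6 and comes back at 18; it forms O1–C2 asymmetrically and closes ring B at C3–C4 by metathesis. Asymmetric allylic etherification of 6 with methyl (2E)-5-{[tert-butyl(dimethyl)silyl]oxy}-3-methylpent-2-en-1-yl carbonate F1 (made separately in the usual way from the corresponding allylic alcohol and methyl chloroformate), Pd2(dba)3·CHCl3 and Trost's diamide bisphosphine ligand of the appropriate handedness should give the tertiary allyl aryl ether aldehyde F2. Acetalisation as in step 7 gives dioxolane F3. Lithiation between the two ether oxygens as in step 8 and quenching with DMF give aldehyde F4. Ph3P=CH2 gives styrene F5. Ring-closing metathesis with the second-generation Grubbs catalyst closes C3=C4 and returns 18.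

**Step 4.**
- Risk: loss or chloride exchange of the benzylic silyl ether, or cleavage of the second methoxy group, because BCl3 is a strong Lewis acid that also binds ether oxygens.
- Fallback: it sets out from 1 and comes back at 6 with no Lewis acid; it is not the first choice because the phenol has two ortho positions. Heating 1 with NaSEt in DMF removes one methyl group to give 3-(hydroxymethyl)-5-methoxyphenol F6. TBDPSCl and imidazole silylate its primary alcohol to give 3-({[tert-butyl(diphenyl)silyl]oxy}methyl)-5-methoxyphenol F7. Magnesium-mediated ortho-formylation (MgCl2, Et3N, paraformaldehyde, MeCN, reflux) at the position para to the methoxy group gives 6.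

**Step 8.**
- Risk: proton transfer from the acetyl group of the amide to the hindered aryllithium (returning 10), or metalation at the benzylic CH2OSi group next to the coordinating acetal.
- Fallback: it sets out from 11 and comes back at 12 by addition and oxidation in place of acyl transfer. 11 is trapped with acetaldehyde to give the carbinol 1-[2-{[(2R)-4-{[tert-butyl(dimethyl)silyl]oxy}butan-2-yl]oxy}-4-({[tert-butyl(diphenyl)silyl]oxy}methyl)-3-(1,3-dioxolan-2-yl)-6-methoxyphenyl]ethan-1-ol F8, and DMP oxidation gives 12.

**Step 16.**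
- Risk: enolisation of the β-aryloxy aldehyde by the basic Grignard reagent, followed by β-elimination of the phenoxide, which would open ring B and lose the C2 configuration.
- Fallback: it sets out from 21 and comes back at 23 through a non-basic organochromium addition (Nozaki–Hiyama–Kishi): 1-bromo-2-methylprop-1-ene, CrCl2 and catalytic NiCl2 in DMF. No new compound is made.

**Step 18.**
- Risk: fluoride-induced ring opening of the β-aryloxy enone, or acetal exchange onto the freed neighbouring hydroxyl if the buffer is too acidic.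
- Fallback: it sets out from 23 and comes back at 27, with desilylation moved in front of the oxidation. Unbuffered TBAF on 23 gives the diol 1-[(2S)-8-(1,3-dioxolan-2-yl)-7-(hydroxymethyl)-5-methoxy-2-methylchroman-2-yl]-4-methylpent-3-en-2-ol F9. One equivalent of 26 with 2,4,6-collidine at −40 °C acylates the primary benzylic hydroxyl to give the hydroxy ester F10. MnO2 oxidises the allylic alcohol to 27, which is hydrolysed as in step 19.

## Further compounds

F1 | step 10 | methyl (2E)-5-{[tert-butyl(dimethyl)silyl]oxy}-3-methylpent-2-en-1-yl carbonate | COC(=O)OC/C=C(\C)CCO[Si](C)(C)C(C)(C)C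
F2 | step 10 | 2-{[(3R)-5-{[tert-butyl(dimethyl)silyl]oxy}-3-methylpent-1-en-3-yl]oxy}-6-({[tert-butyl(diphenyl)silyl]oxy}methyl)-4-methoxybenzaldehyde | COc1cc(O[C@](C)(CCO[Si](C)(C)C(C)(C)C)C=C)c(C=O)c(CO[Si](c2ccccc2)(c2ccccc2)C(C)(C)C)c1
F3 | step 10 | 2-[2-{[(3R)-5-{[tert-butyl(dimethyl)silyl]oxy}-3-methylpent-1-en-3-yl]oxy}-6-({[tert-butyl(diphenyl)silyl]oxy}methyl)-4-methoxyphenyl]-1,3-dioxolane | COc1cc(O[C@](C)(CCO[Si](C)(C)C(C)(C)C)C=C)c(C2OCCO2)c(CO[Si](c2ccccc2)(c2ccccc2)C(C)(C)C)c1
F4 | step 10 | 2-{[(3R)-5-{[tert-butyl(dimethyl)silyl]oxy}-3-methylpent-1-en-3-yl]oxy}-4-({[tert-butyl(diphenyl)silyl]oxy}methyl)-3-(1,3-dioxolan-2-yl)-6-methoxybenzaldehyde | COc1c(C=O)c(O[C@](C)(CCO[Si](C)(C)C(C)(C)C)C=C)c(C2OCCO2)c(CO[Si](c2ccccc2)(c2ccccc2)C(C)(C)C)c1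
F5 | step 10 | 2-[2-{[(3R)-5-{[tert-butyl(dimethyl)silyl]oxy}-3-methylpent-1-en-3-yl]oxy}-6-({[tert-butyl(diphenyl)silyl]oxy}methyl)-3-ethenyl-4-methoxyphenyl]-1,3-dioxolane | COc1c(C=C)c(O[C@](C)(CCO[Si](C)(C)C(C)(C)C)C=C)c(C2OCCO2)c(CO[Si](c2ccccc2)(c2ccccc2)C(C)(C)C)c1
F6 | step 4 | 3-(hydroxymethyl)-5-methoxyphenol | COc1cc(O)cc(CO)c1
F7 | step 4 | 3-({[tert-butyl(diphenyl)silyl]oxy}methyl)-5-methoxyphenol | COc1cc(O)cc(CO[Si](c2ccccc2)(c2ccccc2)C(C)(C)C)c1
F8 | step 8 | 1-[2-{[(2R)-4-{[tert-butyl(dimethyl)silyl]oxy}butan-2-yl]oxy}-4-({[tert-butyl(diphenyl)silyl]oxy}methyl)-3-(1,3-dioxolan-2-yl)-6-methoxyphenyl]ethan-1-ol (both carbinol epimers) | COc1c(C(C)O)c(O[C@H](C)CCO[Si](C)(C)C(C)(C)C)c(C2OCCO2)c(CO[Si](c2ccccc2)(c2ccccc2)C(C)(C)C)c1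
F0 | step 16 | none | none
F9 | step 18 | 1-[(2S)-8-(1,3-dioxolan-2-yl)-7-(hydroxymethyl)-5-methoxy-2-methylchroman-2-yl]-4-methylpent-3-en-2-ol (both carbinol epimers) | OCc1cc(OC)c2c(c1C3OCCO3)O[C@](C)(CC(O)C=C(C)C)CC2
F10 | step 18 | [(2S)-8-(1,3-dioxolan-2-yl)-2-(2-hydroxy-4-methylpent-3-en-1-yl)-5-methoxy-2-methylchroman-7-yl]methyl hexadecanoate (both carbinol epimers) | CCCCCCCCCCCCCCCC(=O)OCc1cc(OC)c2c(c1C3OCCO3)O[C@](C)(CC(O)C=C(C)C)CC2
A1 | alternative 1 | methyl (2R)-7-({[tert-butyl(dimethyl)silyl]oxy}methyl)-2-methyl-2-(4-methylpent-3-en-1-yl)-5-oxo-3,4-dihydro-2H,5H-pyrano[4,3-b]pyran-8-carboxylate | O=C1OC(CO[Si](C)(C)C(C)(C)C)=C(C(=O)OC)C2=C1CC[C@@](C)(CCC=C(C)C)O2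
A2 | alternative 1 | 1,1-dimethoxyethene | C=C(OC)OC
A3 | alternative 1 | methyl (2R)-7-({[tert-butyl(dimethyl)silyl]oxy}methyl)-5-methoxy-2-methyl-2-(4-methylpent-3-en-1-yl)chroman-8-carboxylate | COC(=O)c1c(CO[Si](C)(C)C(C)(C)C)cc(OC)c2c1O[C@](C)(CCC=C(C)C)CC2
A4 | alternative 2 | 7-iodo-5-methoxy-2-benzofuran-1(3H)-one | O=C1OCc2cc(OC)cc(I)c12
A5 | alternative 2 | (3R)-1-iodo-3,7-dimethyloct-6-en-3-ol | ICC[C@](C)(O)CCC=C(C)C
A6 | alternative 2 | (2R)-5-methoxy-2-methyl-2-(4-methylpent-3-en-1-yl)chroman carrying a γ-lactone across C7–C8 (carbonyl on C8, OCH2 on C7) | O=C1OCc2cc(OC)c3c(c12)O[C@](C)(CCC=C(C)C)CC3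
A7 | alternative 3 | [2-formyl-3-hydroxy-4-(hydroxymethyl)-5-methoxyphenyl]methyl hexadecanoate | CCCCCCCCCCCCCCCC(=O)OCc1cc(OC)c(CO)c(O)c1C=O
A8 | alternative 3 | tert-butyl{[(3Z)-2,6-dimethylhepta-1,3,5-trien-4-yl]oxy}dimethylsilane | C=C(C)/C=C(\O[Si](C)(C)C(C)(C)C)C=C(C)C
A9 | alternative 3 | (2-formyl-5-methoxy-4-methylidene-3-oxocyclohexa-1,5-dien-1-yl)methyl hexadecanoate | CCCCCCCCCCCCCCCC(=O)OCC1=C(C=O)C(=O)C(=C)C(OC)=C1
A10 | alternative 3 | [(2S)-2-[(1Z)-2-{[tert-butyl(dimethyl)silyl]oxy}-4-methylpenta-1,3-dien-1-yl]-8-formyl-5-methoxy-2-methylchroman-7-yl]methyl hexadecanoate | CCCCCCCCCCCCCCCC(=O)OCc1cc(OC)c2c(c1C=O)O[C@](C)(/C=C(\O[Si](C)(C)C(C)(C)C)C=C(C)C)CC2
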